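Ring B (C5–C10) hides a mirror plane through C6 and C9: O6 lies para to the C9 carbinol, and both neighbours of C9 (C8 and C10) carry a methyl group. The decalin is therefore traced back to an achiral 4-alkyl-4-hydroxy-3,5-dimethylcyclohexa-2,5-dienone, obtained by oxidising the corresponding phenol. One copper-catalysed, ligand-controlled 1,4-addition of homoprenylmagnesium bromide breaks this symmetry: it forms C10–C1, creates the quaternary C10 and makes C9 stereogenic in a single operation. Ring A is then closed at C4–C5 by tert-alkylation of a C5–C6 silyl enol ether, C6 and C8 are set from the enone, and the butenolide is joined last at C12–C13.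

Key step: step 6

Assumption: the sense of induction of the chiral NHC ligand on the p-quinol cannot be predicted safely, so the ligand antipode that leads to the (4S,5S) adduct is chosen after a test run. Labdane numbering is used throughout, with α the face of 5-H and O9 and β the face of C20.

Step 1
Reactants: 1 4-bromo-3,5-dimethylphenol
Product: 2 2-bromo-5-(methoxymethoxy)-1,3-dimethylbenzene
Conditions: MOMCl, i-Pr2NEt, CH2Cl2, 0 °C → rt
Reagents that add atoms: chloromethyl methyl ether (MOMCl), COCCl
Why: Base-mediated O-alkylation of the phenol gives an acetal-type protecting group that tolerates the organolithium and alkoxide chemistry of step 2 and later falls off under mild acid that leaves a benzyl ether alone.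

Step 2
Reactants: 2 2-bromo-5-(methoxymethoxy)-1,3-dimethylbenzene; 3 ethylene oxide
Product: 6 2-[2-(benzyloxy)ethyl]-5-(methoxymethoxy)-1,3-dimethylbenzene, via aryllithium 4 (not isolated), via lithium alkoxide 5 (not isolated)
Conditions: n-BuLi, THF, −78 °C; 3, −78 °C → rt; then BnBr, Bu4NI (10 mol %), DMPU, rt → 45 °C
Reagents that add atoms: benzyl bromide, BrCc1ccccc1
Why: Bromine–lithium exchange at −78 °C is far faster than ortho-metalation next to the MOM group, the aryllithium opens the unsubstituted epoxide by SN2 attack (C9–C11 bond), and the alkoxide is benzylated in the same flask by Williamson etherification, which saves one isolation.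

Step 3
Reactants: 6 2-[2-(benzyloxy)ethyl]-5-(methoxymethoxy)-1,3-dimethylbenzene
Product: 7 4-[2-(benzyloxy)ethyl]-3,5-dimethylphenol
Conditions: HCl (cat.), MeOH, 45 °C
Reagents that add atoms: none
Why: Acid-catalysed transacetalisation to methanol releases the phenol, while the primary alkyl benzyl ether is inert under these conditions.

Step 4
Reactants: 7 4-[2-(benzyloxy)ethyl]-3,5-dimethylphenol
Product: 8 4-[2-(benzyloxy)ethyl]-4-hydroxy-3,5-dimethylcyclohexa-2,5-dien-1-one (achiral p-quinol)
Conditions: PhI(OAc)2, MeCN/H2O (3:1), 0 °C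
Reagents that add atoms: water, O
Why: In this hypervalent-iodine oxidative dearomatisation of a 4-alkylphenol, ligand exchange at iodine(III) and loss of iodobenzene make the alkyl-bearing para carbon C9 electrophilic so that water adds there, the benzyl-capped side chain cannot compete because it could only close a four-membered ring, and the product is achiral since C6 and C9 lie on its mirror plane.

Step 5
Reactants: 9 5-bromo-2-methylpent-2-ene
Product: 10 (4-methylpent-3-en-1-yl)magnesium bromide
Conditions: Mg turnings (I2-activated), Et2O, gentle reflux; titrated before use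
Reagents that add atoms: magnesium, [Mg]
Why: This is a standard Grignard formation from a primary bromide, and the homoallyl/cyclopropylcarbinyl equilibrium lies on the open-chain side and merely exchanges C1 and C2, so the constitution is unaffected.

Step 6
Reactants: 8 4-[2-(benzyloxy)ethyl]-4-hydroxy-3,5-dimethylcyclohexa-2,5-dien-1-one; 10 (4-methylpent-3-en-1-yl)magnesium bromide
Product: 13 (4S,5S)-4-[2-(benzyloxy)ethyl]-4-hydroxy-3,5-dimethyl-5-(4-methylpent-3-en-1-yl)cyclohex-2-en-1-one, via magnesium alkoxide 11 (not isolated), via magnesium enolate 12 (not isolated)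
Conditions: 8, 10 (1.05 equiv), Et2O/CH2Cl2, −78 °C (gives 11); this solution added over 1 h to 10 (1.5 equiv), Cu(OTf)2 (5 mol %), chiral N-mesityl-N′-(1-hydroxy-4-methylpentan-2-yl)imidazolinium hexafluorophosphate (NHC precursor, 7 mol %), Et2O, −30 °C; sat. aq NH4Cl
Reagents that add atoms: none
Why: Proposed new method: the first equivalent of 10 converts O9–H into the bromomagnesium alkoxide 11, after which the NHC–copper(I) alkyl formed from 10 π-binds one enone arm, adds oxidatively at its β-carbon C10 to a copper(III) species and reductively eliminates, giving the C10–C1 bond and the C5–C6 magnesium enolate 12. The closest known reaction types are NHC–copper-catalysed additions of Grignard reagents to 3-methylcyclohexenones that build quaternary carbons, copper-catalysed desymmetrising 1,4-additions to 4,4-disubstituted cyclohexadienones, and hydroxyl-directed syn 1,4-additions of Grignard reagents to p-quinols; their combination on a 3,5-dimethyl p-quinol is untested. No ring is closed in this step. C10 is set by entry of C1 on the face that carries O9, favoured both by the magnesium alkoxide, which can hold the organometallic on its side, and by the bulkier CH2CH2OBn group on the opposite side, whereas C9 becomes stereogenic only because one of the two arms reacts, a choice made by the chiral ligand. On the O9 face the two β-carbons present opposite enantiofaces, so a ligand that reads the enantioface selects a single arm, and no regiochemical question arises because the arms are identical until this event. 1,2-Attack at C6 and the racemic uncatalysed directed addition are held back by copper catalysis, ether solvent, low temperature and slow mixing, and a second addition cannot follow because the product remains an enolate until the quench.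

Step 7
Reactants: 13 (4S,5S)-4-[2-(benzyloxy)ethyl]-4-hydroxy-3,5-dimethyl-5-(4-methylpent-3-en-1-yl)cyclohex-2-en-1-one
Product: 14 (4S,5S)-4-[2-(benzyloxy)ethyl]-5-(4-chloro-4-methylpentyl)-4-hydroxy-3,5-dimethylcyclohex-2-en-1-one
Conditions: dry HCl (g), CH2Cl2, −20 → 0 °C
Reagents that add atoms: hydrogen chloride, Cl
Why: In this Markovnikov hydrochlorination only the electron-rich trisubstituted alkene is protonated at carbon (C3) and chloride captures the tertiary C4 cation, which stores the cation in a form that a Lewis acid can release later without the Brønsted acid that would merely protodesilylate an enol ether.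

Step 8
Reactants: 14 (4S,5S)-4-[2-(benzyloxy)ethyl]-5-(4-chloro-4-methylpentyl)-4-hydroxy-3,5-dimethylcyclohex-2-en-1-one
Product: 16 6,9-bis-O-triethylsilyl derivative of 14 (cross-conjugated C5=C6/C7=C8 silyl dienol ether; C9 and C10 as in 13), via dilithium salt 15 (not isolated)
Conditions: LDA (2.3 equiv), THF, −78 °C; TESOTf (3 equiv), −78 → −30 °C; cold aq NaHCO3, used without delay
Reagents that add atoms: triethylsilyl trifluoromethanesulfonate (TESOTf), CC[Si](CC)(CC)OS(=O)(=O)C(F)(F)F
Why: After O9–H, kinetic deprotonation of the enone by a lithium amide takes the α′ proton at C5 (the behaviour known from isophorone), whereas silyl triflate/amine conditions would drift to the extended C6=C7/C8=C17 dienol ether, and the silyl triflate then caps both the enolate oxygen and the hindered tertiary alkoxide while the tertiary chloride is inert to LDA at −78 °C.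

Step 9
Reactants: 16 6,9-bis-O-triethylsilyl derivative of 14
Product: 17 12-benzyloxy-9α-triethylsilyloxy-13,14,15,16-tetranorlabd-7-en-6-one as a mixture of C5 epimers
Conditions: TiCl4 (1.1 equiv), CH2Cl2, −78 → −45 °C; then H2O at low temperature, NaHCO3 wash
Reagents that add atoms: none
Why: This is a Lewis-acid-mediated α-tert-alkylation of a silyl enol ether (Reetz alkylation) run intramolecularly, in which TiCl4 abstracts chloride, nucleophilic C5 captures the tertiary C4 cation in a six-membered closure and loss of the silyl group restores the enone, the absence of Brønsted acid and of a free C6 carbonyl shutting off protodesilylation and Prins-type attack on C6; the stereoelectronically preferred axial attack may favour the cis-fused C5 epimer, which step 10 corrects.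

Step 10
Reactants: 17 12-benzyloxy-9α-triethylsilyloxy-13,14,15,16-tetranorlabd-7-en-6-one (C5 epimers)
Product: 18 12-benzyloxy-9α-triethylsilyloxy-13,14,15,16-tetranorlabd-7-en-6-one (trans-fused: 5α-H, 10β-CH3)
Conditions: NaOMe (0.2 equiv), MeOH/THF, rt → 40 °C
Reagents that add atoms: none
Why: Base-catalysed epimerisation through the cross-conjugated C5–C6 dienolate touches only C5, the sole enolisable stereocentre, and the trans-fused 5α-H isomer, with the quaternary C4 equatorial on ring B and clear of the axial 9α-silyloxy group, should be the thermodynamic sink as in natural 6-oxolabdanes.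

Step 11
Reactants: 18 12-benzyloxy-9α-triethylsilyloxy-13,14,15,16-tetranorlabd-7-en-6-one
Product: 19 12-benzyloxy-9α-triethylsilyloxy-13,14,15,16-tetranorlabd-7-en-6β-ol
Conditions: NaBH4, CeCl3·7H2O, MeOH/THF, −40 → 0 °C
Reagents that add atoms: none
Why: In this Luche 1,2-reduction the β face of C6 is screened by the two syn-axial methyl groups C19 and C20, so hydride enters from the α face and gives the axial 6β-alcohol, with cerium(III) suppressing 1,4-reduction.

Step 12
Reactants: 19 12-benzyloxy-9α-triethylsilyloxy-13,14,15,16-tetranorlabd-7-en-6β-ol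
Product: 20 12-benzyloxy-9α-triethylsilyloxy-13,14,15,16-tetranorlabdan-6β-ol (8β-H, 8α-CH3)
Conditions: [Ir(cod)(PCy3)(py)]PF6 (5–10 mol %), H2, CH2Cl2, rt
Reagents that add atoms: none
Why: In this hydroxyl-directed homogeneous hydrogenation with Crabtree's catalyst, iridium binds the 6β-OH and delivers both hydrogens to the β face of C7=C8 while the axial 9α-silyloxy group shields the α face, so C8 receives its β-H and equatorial α-methyl, and benzyl ethers are not cleaved by this catalyst.

Step 13
Reactants: 20 12-benzyloxy-9α-triethylsilyloxy-13,14,15,16-tetranorlabdan-6β-ol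
Product: 21 6β-acetoxy-12-benzyloxy-9α-triethylsilyloxy-13,14,15,16-tetranorlabdane
Conditions: Ac2O, DMAP, pyridine, 50 °C
Reagents that add atoms: acetic anhydride, CC(=O)OC(C)=O
Why: DMAP-catalysed acyl transfer forces the hindered axial 6β-alcohol, the only free hydroxyl in the molecule, to react with retention at C6.

Step 14
Reactants: 21 6β-acetoxy-12-benzyloxy-9α-triethylsilyloxy-13,14,15,16-tetranorlabdane
Product: 22 6β-acetoxy-9α-triethylsilyloxy-13,14,15,16-tetranorlabdan-12-ol
Conditions: H2 (1 atm), 10 % Pd/C, EtOAc, rt
Reagents that add atoms: none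
Why: Heterogeneous hydrogenolysis cleaves the benzylic C–O bond with no alkene left to reduce, and ethyl acetate instead of methanol avoids the palladium-induced solvolysis of triethylsilyl ethers.

Step 15
Reactants: 22 6β-acetoxy-9α-triethylsilyloxy-13,14,15,16-tetranorlabdan-12-ol
Product: 23 6β-acetoxy-12-iodo-9α-triethylsilyloxy-13,14,15,16-tetranorlabdane
Conditions: I2, PPh3, imidazole, CH2Cl2, 0 °C → rt
Reagents that add atoms: iodine, II
Why: In this Appel-type iodination the primary alcohol is activated as an alkoxyphosphonium ion and displaced by iodide in an SN2 step under near-neutral conditions that leave the acetate and the tertiary silyl ether untouched.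

Step 16
Reactants: 23 6β-acetoxy-12-iodo-9α-triethylsilyloxy-13,14,15,16-tetranorlabdane; 24 3-bromofuran-2(5H)-one
Product: 26 6β-acetoxy-9α-triethylsilyloxylabd-13-en-16,15-olide, via alkylzinc iodide 25 (not isolated)
Conditions: Zn dust (activated with TMSCl/1,2-dibromoethane), LiCl, THF, 40 °C; then 24, PdCl2(dppf) (5 mol %), THF, rt → 45 °C
Reagents that add atoms: none
Why: LiCl-assisted zinc insertion into the primary iodide gives an alkylzinc reagent that tolerates acetate and silyl ether, and the sp3–sp2 Negishi coupling (oxidative addition into the activated α-C–Br bond, transmetalation, reductive elimination) forms C12–C13 without any base that would harm the butenolide, the bidentate dppf curbing β-hydride elimination.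

Step 17
Reactants: 26 6β-acetoxy-9α-triethylsilyloxylabd-13-en-16,15-olide
Product: 27 (5S,6R,8R,9R,10S)-6-acetoxy-9-hydroxylabd-13-en-16,15-olide (CNP0205088.1)
Conditions: HF·pyridine, THF, 0 °C → rt
Reagents that add atoms: none
Why: Fluoride-driven Si–O cleavage under mildly acidic conditions spares the acetate and the base-sensitive butenolide and does not ionise the tertiary C9–O bond, so no stereocentre is touched.

Compound list
1 | 4-bromo-3,5-dimethylphenol | Cc1cc(O)cc(C)c1Br | starting material
2 | 2-bromo-5-(methoxymethoxy)-1,3-dimethylbenzene | COCOc1cc(C)c(Br)c(C)c1 | intermediate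
3 | ethylene oxide | C1CO1 | starting material
4 | [4-(methoxymethoxy)-2,6-dimethylphenyl]lithium (not isolated) | [Li]c1c(C)cc(OCOC)cc1C | intermediate
5 | lithium 2-[4-(methoxymethoxy)-2,6-dimethylphenyl]ethoxide (not isolated) | [Li]OCCc1c(C)cc(OCOC)cc1C | intermediate
6 | 2-[2-(benzyloxy)ethyl]-5-(methoxymethoxy)-1,3-dimethylbenzene | COCOc1cc(C)c(CCOCc2ccccc2)c(C)c1 | intermediate
7 | 4-[2-(benzyloxy)ethyl]-3,5-dimethylphenol | Cc1cc(O)cc(C)c1CCOCc1ccccc1 | intermediate
8 | 4-[2-(benzyloxy)ethyl]-4-hydroxy-3,5-dimethylcyclohexa-2,5-dien-1-one (achiral) | O=C1C=C(C)C(O)(CCOCc2ccccc2)C(C)=C1 | intermediate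
9 | 5-bromo-2-methylpent-2-ene | CC(C)=CCCBr | starting material
10 | (4-methylpent-3-en-1-yl)magnesium bromide | CC(C)=CCC[Mg]Br | intermediate
11 | bromomagnesium alkoxide of 8 (not isolated) | O=C1C=C(C)C(O[Mg]Br)(CCOCc2ccccc2)C(C)=C1 | intermediate
12 | bis(bromomagnesium) salt of 13, C5–C6 enolate and C9 alkoxide (not isolated) | Br[Mg]OC1=C[C@](C)(CCC=C(C)C)[C@@](O[Mg]Br)(CCOCc2ccccc2)C(C)=C1 | intermediate
13 | (4S,5S)-4-[2-(benzyloxy)ethyl]-4-hydroxy-3,5-dimethyl-5-(4-methylpent-3-en-1-yl)cyclohex-2-en-1-one (9α-OH, 10β-CH3) | O=C1C=C(C)[C@](O)(CCOCc2ccccc2)[C@@](C)(CCC=C(C)C)C1 | intermediate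
14 | (4S,5S)-4-[2-(benzyloxy)ethyl]-5-(4-chloro-4-methylpentyl)-4-hydroxy-3,5-dimethylcyclohex-2-en-1-one | O=C1C=C(C)[C@](O)(CCOCc2ccccc2)[C@@](C)(CCCC(C)(C)Cl)C1 | intermediate
15 | dilithium salt of 14, C5–C6 enolate and C9 alkoxide (not isolated) | [Li]OC1=C[C@](C)(CCCC(C)(C)Cl)[C@@](O[Li])(CCOCc2ccccc2)C(C)=C1 | intermediate
16 | 6,9-bis-O-triethylsilyl derivative of 14 (C5=C6/C7=C8 silyl dienol ether) | CC[Si](CC)(CC)OC1=C[C@](C)(CCCC(C)(C)Cl)[C@@](O[Si](CC)(CC)CC)(CCOCc2ccccc2)C(C)=C1 | intermediate
17 | 12-benzyloxy-9α-triethylsilyloxy-13,14,15,16-tetranorlabd-7-en-6-one, C5 epimers (C5 left open) | O=C1C=C(C)[C@](O[Si](CC)(CC)CC)(CCOCc2ccccc2)[C@@]2(C)CCCC(C)(C)C12 | intermediate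
18 | 12-benzyloxy-9α-triethylsilyloxy-13,14,15,16-tetranorlabd-7-en-6-one (5α-H, trans-fused) | O=C1C=C(C)[C@](O[Si](CC)(CC)CC)(CCOCc2ccccc2)[C@@]2(C)CCCC(C)(C)[C@H]12 | intermediate
19 | 12-benzyloxy-9α-triethylsilyloxy-13,14,15,16-tetranorlabd-7-en-6β-ol | O[C@@H]1C=C(C)[C@](O[Si](CC)(CC)CC)(CCOCc2ccccc2)[C@@]2(C)CCCC(C)(C)[C@H]12 | intermediate
20 | 12-benzyloxy-9α-triethylsilyloxy-13,14,15,16-tetranorlabdan-6β-ol (8α-CH3) | O[C@@H]1C[C@@H](C)[C@](O[Si](CC)(CC)CC)(CCOCc2ccccc2)[C@@]2(C)CCCC(C)(C)[C@H]12 | intermediate
21 | 6β-acetoxy-12-benzyloxy-9α-triethylsilyloxy-13,14,15,16-tetranorlabdane | CC(=O)O[C@@H]1C[C@@H](C)[C@](O[Si](CC)(CC)CC)(CCOCc2ccccc2)[C@@]2(C)CCCC(C)(C)[C@H]12 | intermediate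
22 | 6β-acetoxy-9α-triethylsilyloxy-13,14,15,16-tetranorlabdan-12-ol | CC(=O)O[C@@H]1C[C@@H](C)[C@](O[Si](CC)(CC)CC)(CCO)[C@@]2(C)CCCC(C)(C)[C@H]12 | intermediate
23 | 6β-acetoxy-12-iodo-9α-triethylsilyloxy-13,14,15,16-tetranorlabdane | CC(=O)O[C@@H]1C[C@@H](C)[C@](O[Si](CC)(CC)CC)(CCI)[C@@]2(C)CCCC(C)(C)[C@H]12 | intermediate
24 | 3-bromofuran-2(5H)-one | O=C1OCC=C1Br | starting material
25 | 12-(iodozincio) analogue of 23 (not isolated) | CC(=O)O[C@@H]1C[C@@H](C)[C@](O[Si](CC)(CC)CC)(CC[Zn]I)[C@@]2(C)CCCC(C)(C)[C@H]12 | intermediate
26 | 6β-acetoxy-9α-triethylsilyloxylabd-13-en-16,15-olide | CC(=O)O[C@@H]1C[C@@H](C)[C@](O[Si](CC)(CC)CC)(CCC2=CCOC2=O)[C@@]2(C)CCCC(C)(C)[C@H]12 | intermediate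
27 | (5S,6R,8R,9R,10S)-6-acetoxy-9-hydroxylabd-13-en-16,15-olide, CNP0205088.1 | CC(=O)O[C@@H]1C[C@@H](C)[C@](O)(CCC2=CCOC2=O)[C@@]2(C)CCCC(C)(C)[C@H]12 | target

Total step count: 17. Longest linear sequence: 16 (steps 1–4 and 6–17, from 1). Step 5 is the only side branch.

Steps most likely to fail

Step 6. Conversion at the crowded β-carbon beside the fully substituted C9 may be sluggish. 1,2-Addition at C6 may intrude, and the uncatalysed alkoxide-directed addition or a mismatch between ligand and alkoxide control may erode the enantiomeric purity. The fallback gives up catalyst control and sets out from 8. Compound 8 is treated with an excess of the achiral magnesium homocuprate prepared from 10 and CuBr·SMe2 (THF/Me2S, −40 °C). This stoichiometric reagent class is known to add to β,β-disubstituted enones and to enter p-quinols on the oxygen-bearing face. It should give 13 together with its mirror image, the (4R,5R)-enone F1, as the racemate. The racemate is resolved by preparative chromatography on a polysaccharide chiral stationary phase, and the route is rejoined at 13.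

Step 9. Proton loss from the C4 cation may outrun C–C bond formation. The Lewis acid may also strip the O9 silyl group and trigger a 1,2-shift towards C8 of the activated enone. The fallback generates the cationic centre from an epoxide instead of a chloride and sets out from 13.
- Buffered m-CPBA (NaHCO3, CH2Cl2, 0 °C) attacks only the electron-rich side-chain alkene and gives the side-chain 3,4-epoxide F2.
- LDA (2.3 equiv) followed by TESCl/DMPU gives the bis-silyl epoxide F3.
- MeAlCl2 (CH2Cl2, −78 °C) opens the epoxide at tertiary C4 in concert with attack of C5. This is an epoxide-initiated cation–enol cyclisation, known with silyl enol ether terminators, and it leads to the 3-hydroxydecalenone F4.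
- The superfluous hydroxyl is removed by Barton–McCombie deoxygenation through the imidazolylthiocarbonyl derivative F5 (1,1′-thiocarbonyldiimidazole, DMAP; then Bu3SnH, AIBN, toluene, 90 °C).

The sequence comes back at 17, ready for the equilibration of step 10.

Step 12. Binding of iridium on the β face next to the axial C20 methyl may be too hindered. The consequences would be poor facial selectivity, slow reduction, or isomerisation of the allylic alcohol to the ketone. The fallback drops the directing effect in favour of thermodynamic control and sets out from 19. Acetylation (Ac2O, DMAP, pyridine) gives the allylic 6β-acetate F6. It is then reduced by metal-hydride hydrogen-atom-transfer hydrogenation (Mn(dpm)3, PhSiH3, t-BuOOH, i-PrOH). In this stepwise radical process the tertiary C8 radical should be quenched towards the more stable equatorial 8α-methyl isomer, and the route is rejoined at 21.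

Further compounds
F1 | step 6 | (4R,5R)-enantiomer of 13, formed with 13 as the racemate | O=C1C=C(C)[C@@](O)(CCOCc2ccccc2)[C@](C)(CCC=C(C)C)C1
F2 | step 9 | side-chain 3,4-epoxide of 13 (both C3 epimers) | O=C1C=C(C)[C@](O)(CCOCc2ccccc2)[C@@](C)(CCC2OC2(C)C)C1
F3 | step 9 | 6,9-bis-O-triethylsilyl dienol ether of F2 | CC[Si](CC)(CC)OC1=C[C@](C)(CCC2OC2(C)C)[C@@](O[Si](CC)(CC)CC)(CCOCc2ccccc2)C(C)=C1
F4 | step 9 | 12-benzyloxy-3-hydroxy-9α-triethylsilyloxy-13,14,15,16-tetranorlabd-7-en-6-one (C3 and C5 open) | O=C1C=C(C)[C@](O[Si](CC)(CC)CC)(CCOCc2ccccc2)[C@@]2(C)CCC(O)C(C)(C)C12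
F5 | step 9 | 3-O-(imidazol-1-ylthiocarbonyl) derivative of F4 | O=C1C=C(C)[C@](O[Si](CC)(CC)CC)(CCOCc2ccccc2)[C@@]2(C)CCC(OC(=S)n3ccnc3)C(C)(C)C12
F6 | step 12 | 6β-acetoxy-12-benzyloxy-9α-triethylsilyloxy-13,14,15,16-tetranorlabd-7-ene | CC(=O)O[C@@H]1C=C(C)[C@](O[Si](CC)(CC)CC)(CCOCc2ccccc2)[C@@]2(C)CCCC(C)(C)[C@H]12
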